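**Retrosynthetic overview**
- The C2=C3 bond of the trienoyl chain is cut by an aldol condensation, giving a 3-acetyl-1,4-dihydroxy-5-(cis-1,4-dihydroxycyclohexyl)pyridin-2-one core and (2E,4E,6R,8S)-4,6,8-trimethyldeca-2,4-dienal.
- The cis-1,4-diol comes from hydrogenation of a 2,3-dioxabicyclo[2.2.2]octene, which is made by [4+2] cycloaddition of singlet oxygen to a 5-(cyclohexa-1,3-dienyl)pyridine N-oxide (key step).
- The pyridine comes from 5-bromo-2,4-dichloropyridine: C3 lithiation/acetylation, double SNAr with benzyl alcohol, N-oxidation, then Suzuki coupling with a dienyl triflate from cyclohexenone.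
- The dienal comes from two formyl olefinations of (2R,4S)-2,4-dimethylhexanal, itself from SN2 (inversion) coupling of the (S)-2-methylbutyl Grignard reagent with tert-butyl (R)-lactate triflate.
- Ring order: pyridine and carbocycle are bought; the only ring formed is the endoperoxide (cycloaddition), which is then opened reductively to fix the diol.

Assumption: the four starting materials (1, 3, 11, 16) are taken as commercial; the cyclohexane ring of the target has a mirror plane through C1' and C4', so only its cis relationship has to be set.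

**Route**

Step 1
Reactants: 1 tert-butyl (R)-lactate
Product: 2 tert-butyl (2R)-2-[(trifluoromethylsulfonyl)oxy]propanoate
Conditions: Tf2O, 2,6-lutidine, CH2Cl2, −78 to 0 °C
Reagents that add atoms: trifluoromethanesulfonic anhydride O=S(=O)(OS(=O)(=O)C(F)(F)F)C(F)(F)F
Why: O-sulfonylation of the secondary alcohol with a hindered base does not touch the stereocentre, so the (R) configuration bought with D-lactate is kept.

Step 2
Reactants: 2 tert-butyl (2R)-2-[(trifluoromethylsulfonyl)oxy]propanoate; 3 (S)-1-bromo-2-methylbutane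
Product: 5 tert-butyl (2R,4S)-2,4-dimethylhexanoate, via Grignard reagent 4 (not isolated)
Conditions: Mg, THF, 40 °C; then 2, ZnCl2 (10 mol%), THF, 0 °C
Reagents that add atoms: none
Why: Zinc-catalysed sp3–sp3 coupling of an α-triflyloxy ester with a primary alkyl Grignard reagent is a clean SN2 inversion, so the lactate carbon becomes the (2R) methyl centre (same letter after the priority change) while the purchased (S) centre β to magnesium is untouched.

Step 3
Reactants: 5 tert-butyl (2R,4S)-2,4-dimethylhexanoate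
Product: 6 (2R,4S)-2,4-dimethylhexan-1-ol
Conditions: LiAlH4, Et2O, 0 °C
Reagents that add atoms: none
Why: Hydride reduction of the ester to the primary alcohol is non-epimerising for the α-centre.

Step 4
Reactants: 6 (2R,4S)-2,4-dimethylhexan-1-ol
Product: 8 (2E,4R,6S)-2,4,6-trimethyloct-2-enal, via aldehyde 7 (not isolated)
Conditions: PhI(OAc)2, TEMPO (10 mol%), CH2Cl2, rt; then Ph3P=C(Me)CHO, toluene, 90 °C
Reagents that add atoms: 2-(triphenylphosphoranylidene)propanal CC(C=O)=P(c1ccccc1)(c1ccccc1)c1ccccc1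
Why: Nitroxyl-catalysed oxidation followed in the same flask by a Wittig reaction with a stabilised formyl ylide gives the E-trisubstituted enal, and the epimerisable aldehyde is never isolated.

Step 5
Reactants: 8 (2E,4R,6S)-2,4,6-trimethyloct-2-enal
Product: 10 (2E,4E,6R,8S)-4,6,8-trimethyldeca-2,4-dienal, via dienimine 9 (not isolated)
Conditions: diethyl [2-(cyclohexylamino)vinyl]phosphonate, NaH, THF, 0 °C to rt; then aq. oxalic acid, rt
Reagents that add atoms: diethyl [2-(cyclohexylamino)vinyl]phosphonate CCOP(=O)(OCC)C=CNC1CCCCC1; water O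
Why: Horner–Wadsworth–Emmons formyl-olefination through the unsaturated imine gives the E-enal after hydrolysis and cannot over-homologate; carbonyl addition is much faster than γ-deprotonation, so the allylic stereocentre is kept.

Step 6
Reactants: 11 5-bromo-2,4-dichloropyridine
Product: 13 1-(5-bromo-2,4-dichloropyridin-3-yl)ethan-1-one, via aryllithium 12 (not isolated)
Conditions: LiN(iPr)2, THF, −78 °C; then MeC(O)N(OMe)Me, −78 to −40 °C; aq. work-up
Reagents that add atoms: N-methoxy-N-methylacetamide CC(=O)N(C)OC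
Why: Directed ortho-metalation takes the hydrogen flanked by both chlorines, and Weinreb acylation of the resulting aryllithium stops at the ketone.

Step 7
Reactants: 13 1-(5-bromo-2,4-dichloropyridin-3-yl)ethan-1-one
Product: 14 1-[2,4-bis(benzyloxy)-5-bromopyridin-3-yl]ethan-1-one
Conditions: BnOH, NaH, THF, 0 °C to rt
Reagents that add atoms: benzyl alcohol OCc1ccccc1
Why: Double SNAr: both chlorides are activated by the ring nitrogen and the ortho acetyl group, whereas the C5 bromide (meta to both) is not displaced.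

Step 8
Reactants: 14 1-[2,4-bis(benzyloxy)-5-bromopyridin-3-yl]ethan-1-one
Product: 15 3-acetyl-2,4-bis(benzyloxy)-5-bromopyridine 1-oxide
Conditions: mCPBA, CH2Cl2, rt
Reagents that add atoms: 3-chloroperoxybenzoic acid OOC(=O)c1cccc(Cl)c1
Why: Peracid N-oxidation of a pyridine whose nitrogen is kept nucleophilic by the 4-alkoxy group, done before any alkene is present; it installs the N–O bond of the final hydroxamic acid.

Step 9
Reactants: 16 cyclohex-2-en-1-one
Product: 17 cyclohexa-1,3-dien-1-yl trifluoromethanesulfonate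
Conditions: Tf2O, 2,6-di-tert-butyl-4-methylpyridine, CH2Cl2, 0 °C to rt
Reagents that add atoms: trifluoromethanesulfonic anhydride O=S(=O)(OS(=O)(=O)C(F)(F)F)C(F)(F)F
Why: O-triflation of the enone and loss of the γ-proton to the hindered base gives the linearly conjugated dienyl triflate (enol triflate formation under thermodynamic control).

Step 10
Reactants: 15 3-acetyl-2,4-bis(benzyloxy)-5-bromopyridine 1-oxide; 17 cyclohexa-1,3-dien-1-yl trifluoromethanesulfonate
Product: 19 3-acetyl-2,4-bis(benzyloxy)-5-(cyclohexa-1,3-dien-1-yl)pyridine 1-oxide, via dienylboronate 18 (not isolated)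
Conditions: 17, B2pin2, PdCl2(dppf), KOAc, dioxane, 80 °C; then 15, K3PO4, H2O (5 equiv), 80 °C
Reagents that add atoms: none
Why: One-pot Miyaura borylation of the enol triflate and Suzuki–Miyaura coupling with the aryl bromide puts the pyridine on the terminus of the diene; N-oxide and ketone tolerate the conditions.

Step 11
Reactants: 19 3-acetyl-2,4-bis(benzyloxy)-5-(cyclohexa-1,3-dien-1-yl)pyridine 1-oxide
Product: 20 racemic 3-acetyl-2,4-bis(benzyloxy)-5-(2,3-dioxabicyclo[2.2.2]oct-5-en-1-yl)pyridine 1-oxide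
Conditions: O2, tetraphenylporphyrin (1 mol%), visible light, CH2Cl2, −20 °C
Reagents that add atoms: dioxygen O=O
Why: Suprafacial [4+2] cycloaddition of singlet oxygen to the cyclic 1,3-diene forms the endoperoxide ring with both new C–O bonds on the same face, which fixes the cis-1,4 relationship; the racemate converges to one achiral diol in the next step.

Step 12
Reactants: 20 racemic 3-acetyl-2,4-bis(benzyloxy)-5-(2,3-dioxabicyclo[2.2.2]oct-5-en-1-yl)pyridine 1-oxide
Product: 21 3-acetyl-1,4-dihydroxy-5-(cis-1,4-dihydroxycyclohexyl)pyridin-2(1H)-one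
Conditions: H2 (1 atm), 10% Pd/C, EtOAc–MeOH, rt
Reagents that add atoms: none
Why: Catalytic hydrogenation cleaves the O–O bond, saturates the ring alkene and removes both benzyl ethers (the 2-benzyloxy N-oxide unmasks as the N-hydroxy-2-pyridone) without touching either carbinol carbon, so the cis-diol is retained.

Step 13
Reactants: 21 3-acetyl-1,4-dihydroxy-5-(cis-1,4-dihydroxycyclohexyl)pyridin-2(1H)-one; 10 (2E,4E,6R,8S)-4,6,8-trimethyldeca-2,4-dienal
Product: 22 3-[(2E,4E,6E,8R,10S)-6,8,10-trimethyldodeca-2,4,6-trienoyl]-1,4-dihydroxy-5-(cis-1,4-dihydroxycyclohexyl)pyridin-2(1H)-one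
Conditions: piperidine (3 equiv), EtOH, 60 °C
Reagents that add atoms: none
Why: Amine-mediated Claisen–Schmidt (Knoevenagel-type aldol) condensation of the 3-acetyl-4-hydroxypyridone methyl group with the non-enolisable dienal gives the thermodynamically favoured E-enone; no stereocentre is involved.

**Compound list**

1 | tert-butyl (R)-lactate | C[C@@H](O)C(=O)OC(C)(C)C | starting material
2 | tert-butyl (2R)-2-[(trifluoromethylsulfonyl)oxy]propanoate | C[C@@H](OS(=O)(=O)C(F)(F)F)C(=O)OC(C)(C)C | intermediate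
3 | (S)-1-bromo-2-methylbutane | CC[C@H](C)CBr | starting material
4 | [(2S)-2-methylbutyl]magnesium bromide | CC[C@H](C)C[Mg]Br | intermediate (not isolated)
5 | tert-butyl (2R,4S)-2,4-dimethylhexanoate | CC[C@H](C)C[C@@H](C)C(=O)OC(C)(C)C | intermediate
6 | (2R,4S)-2,4-dimethylhexan-1-ol | CC[C@H](C)C[C@@H](C)CO | intermediate
7 | (2R,4S)-2,4-dimethylhexanal | CC[C@H](C)C[C@@H](C)C=O | intermediate (not isolated)
8 | (2E,4R,6S)-2,4,6-trimethyloct-2-enal | CC[C@H](C)C[C@@H](C)/C=C(C)/C=O | intermediate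
9 | (2E,4E,6R,8S)-N-cyclohexyl-4,6,8-trimethyldeca-2,4-dien-1-imine | CC[C@H](C)C[C@@H](C)/C=C(C)/C=C/C=NC1CCCCC1 | intermediate (not isolated)
10 | (2E,4E,6R,8S)-4,6,8-trimethyldeca-2,4-dienal | CC[C@H](C)C[C@@H](C)/C=C(C)/C=C/C=O | intermediate
11 | 5-bromo-2,4-dichloropyridine | Clc1cc(Cl)c(Br)cn1 | starting material
12 | (5-bromo-2,4-dichloropyridin-3-yl)lithium | [Li]c1c(Cl)ncc(Br)c1Cl | intermediate (not isolated)
13 | 1-(5-bromo-2,4-dichloropyridin-3-yl)ethan-1-one | CC(=O)c1c(Cl)ncc(Br)c1Cl | intermediate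
14 | 1-[2,4-bis(benzyloxy)-5-bromopyridin-3-yl]ethan-1-one | CC(=O)c1c(OCc2ccccc2)ncc(Br)c1OCc1ccccc1 | intermediate
15 | 3-acetyl-2,4-bis(benzyloxy)-5-bromopyridine 1-oxide | CC(=O)c1c(OCc2ccccc2)[n+]([O-])cc(Br)c1OCc1ccccc1 | intermediate
16 | cyclohex-2-en-1-one | O=C1C=CCCC1 | starting material
17 | cyclohexa-1,3-dien-1-yl trifluoromethanesulfonate | O=S(=O)(OC1=CC=CCC1)C(F)(F)F | intermediate
18 | 2-(cyclohexa-1,3-dien-1-yl)-4,4,5,5-tetramethyl-1,3,2-dioxaborolane | CC1(C)OB(OC1(C)C)C1=CC=CCC1 | intermediate (not isolated)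
19 | 3-acetyl-2,4-bis(benzyloxy)-5-(cyclohexa-1,3-dien-1-yl)pyridine 1-oxide | CC(=O)c1c(OCc2ccccc2)[n+]([O-])cc(C2=CC=CCC2)c1OCc1ccccc1 | intermediate
20 | 3-acetyl-2,4-bis(benzyloxy)-5-(2,3-dioxabicyclo[2.2.2]oct-5-en-1-yl)pyridine 1-oxide (racemic, one enantiomer drawn) | CC(=O)c1c(OCc2ccccc2)[n+]([O-])cc([C@]23C=C[C@H](CC2)OO3)c1OCc1ccccc1 | intermediate
21 | 3-acetyl-1,4-dihydroxy-5-(cis-1,4-dihydroxycyclohexyl)pyridin-2(1H)-one | CC(=O)c1c(O)c([C@]2(O)CC[C@@H](O)CC2)cn(O)c1=O | intermediate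
22 | 3-[(2E,4E,6E,8R,10S)-6,8,10-trimethyldodeca-2,4,6-trienoyl]-1,4-dihydroxy-5-(cis-1,4-dihydroxycyclohexyl)pyridin-2(1H)-one (CNP0174796.2) | CC[C@H](C)C[C@@H](C)/C=C(C)/C=C/C=C/C(=O)c1c(O)c([C@]2(O)CC[C@@H](O)CC2)cn(O)c1=O | target

**Step count and risks**

Total: 13 steps. Longest linear sequence: 7 steps (11 → 13 → 14 → 15 → 19 → 20 → 21 → 22); the side chain is 5 steps plus the final union.

Steps most likely to fail:

1. Step 13 (condensation on the unprotected, polar tetra-hydroxy core). Fallback: set out from 21 and separate C–C bond formation from dehydration. Silylate 21 in THF with N,O-bis(trimethylsilyl)acetamide to give 3-acetyl-1,4-bis(trimethylsilyloxy)-5-[cis-1,4-bis(trimethylsilyloxy)cyclohexyl]pyridin-2(1H)-one F1. Deprotonate its acetyl group with LiN(SiMe3)2 at −78 °C and add dienal 10 to give the silylated aldol adduct F2 (both carbinol epimers). Methanolysis (K2CO3, MeOH, 0 °C) frees the hydroxyl groups to give the β-hydroxy ketone F3. E1cB dehydration of this allylic aldol (DBU, THF, 40 °C) comes back to the route at 22.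

2. Step 10 (dienyl boronate may protodeboronate or aromatise, and the activated benzyloxy groups of the N-oxide may suffer SNAr by the base). Fallback: set out from 15 and make the second ring double bond only after the C–C bond exists. Suzuki coupling of 15 with commercial 2-(1,4-dioxaspiro[4.5]dec-7-en-8-yl)-4,4,5,5-tetramethyl-1,3,2-dioxaborolane (PdCl2(dppf), K3PO4, dioxane, 80 °C) gives 3-acetyl-2,4-bis(benzyloxy)-5-(1,4-dioxaspiro[4.5]dec-7-en-8-yl)pyridine 1-oxide F4. Acetal hydrolysis (1 M HCl, THF, rt) gives 3-acetyl-2,4-bis(benzyloxy)-5-(4-oxocyclohex-1-en-1-yl)pyridine 1-oxide F5. NaBH4 (MeOH, −40 °C) reduces only the unhindered ring ketone to 3-acetyl-2,4-bis(benzyloxy)-5-(4-hydroxycyclohex-1-en-1-yl)pyridine 1-oxide F6. MsCl/Et3N gives the mesylate 3-acetyl-2,4-bis(benzyloxy)-5-[4-(methylsulfonyloxy)cyclohex-1-en-1-yl]pyridine 1-oxide F7, and DBU (toluene, 70 °C) eliminates toward the allylic hydrogen, coming back to the route at 19.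

3. Step 12 (palladium may rearrange the endoperoxide, or over-reduce the N–O or tertiary C–O bond while four reductions run together). Fallback: set out from 20 and reduce in chemoselective stages. Thiourea (MeOH, rt) cleaves only the O–O bond to give racemic 3-acetyl-2,4-bis(benzyloxy)-5-(cis-1,4-dihydroxycyclohex-2-en-1-yl)pyridine 1-oxide F8. Diimide (KO2CN=NCO2K, AcOH, MeOH, 0 °C to rt) saturates the ring alkene to give 3-acetyl-2,4-bis(benzyloxy)-5-(cis-1,4-dihydroxycyclohexyl)pyridine 1-oxide F9. Brief transfer hydrogenolysis (Pd(OH)2/C, cyclohexa-1,4-diene, EtOH, rt) removes the two benzyl groups and comes back to the route at 21.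

**Further compounds**

F1 | step 13 | 3-acetyl-1,4-bis(trimethylsilyloxy)-5-[cis-1,4-bis(trimethylsilyloxy)cyclohexyl]pyridin-2(1H)-one | CC(=O)c1c(O[Si](C)(C)C)c([C@]2(O[Si](C)(C)C)CC[C@@H](O[Si](C)(C)C)CC2)cn(O[Si](C)(C)C)c1=O
F2 | step 13 | 3-[(4E,6E,8R,10S)-3-hydroxy-6,8,10-trimethyldodeca-4,6-dienoyl]-1,4-bis(trimethylsilyloxy)-5-[cis-1,4-bis(trimethylsilyloxy)cyclohexyl]pyridin-2(1H)-one (C3 epimers) | CC[C@H](C)C[C@@H](C)/C=C(C)/C=C/C(O)CC(=O)c1c(O[Si](C)(C)C)c([C@]2(O[Si](C)(C)C)CC[C@@H](O[Si](C)(C)C)CC2)cn(O[Si](C)(C)C)c1=O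
F3 | step 13 | 3-[(4E,6E,8R,10S)-3-hydroxy-6,8,10-trimethyldodeca-4,6-dienoyl]-1,4-dihydroxy-5-(cis-1,4-dihydroxycyclohexyl)pyridin-2(1H)-one (C3 epimers) | CC[C@H](C)C[C@@H](C)/C=C(C)/C=C/C(O)CC(=O)c1c(O)c([C@]2(O)CC[C@@H](O)CC2)cn(O)c1=O
F4 | step 10 | 3-acetyl-2,4-bis(benzyloxy)-5-(1,4-dioxaspiro[4.5]dec-7-en-8-yl)pyridine 1-oxide | CC(=O)c1c(OCc2ccccc2)[n+]([O-])cc(C2=CCC3(CC2)OCCO3)c1OCc1ccccc1
F5 | step 10 | 3-acetyl-2,4-bis(benzyloxy)-5-(4-oxocyclohex-1-en-1-yl)pyridine 1-oxide | CC(=O)c1c(OCc2ccccc2)[n+]([O-])cc(C2=CCC(=O)CC2)c1OCc1ccccc1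
F6 | step 10 | 3-acetyl-2,4-bis(benzyloxy)-5-(4-hydroxycyclohex-1-en-1-yl)pyridine 1-oxide (racemic) | CC(=O)c1c(OCc2ccccc2)[n+]([O-])cc(C2=CCC(O)CC2)c1OCc1ccccc1
F7 | step 10 | 3-acetyl-2,4-bis(benzyloxy)-5-[4-(methylsulfonyloxy)cyclohex-1-en-1-yl]pyridine 1-oxide (racemic) | CC(=O)c1c(OCc2ccccc2)[n+]([O-])cc(C2=CCC(OS(C)(=O)=O)CC2)c1OCc1ccccc1
F8 | step 12 | 3-acetyl-2,4-bis(benzyloxy)-5-(cis-1,4-dihydroxycyclohex-2-en-1-yl)pyridine 1-oxide (racemic, one enantiomer drawn) | CC(=O)c1c(OCc2ccccc2)[n+]([O-])cc([C@]2(O)C=C[C@@H](O)CC2)c1OCc1ccccc1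
F9 | step 12 | 3-acetyl-2,4-bis(benzyloxy)-5-(cis-1,4-dihydroxycyclohexyl)pyridine 1-oxide | CC(=O)c1c(OCc2ccccc2)[n+]([O-])cc([C@]2(O)CC[C@@H](O)CC2)c1OCc1ccccc1
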